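The numbers in the tables are calculated with constants of no real substance, and the scatter is random.

The constants of the steps are hidden, but a rate of approach can be read from the readings.

| flask | free monomer | protic impurity | initiator | remark | time |
|---|---|---|---|---|---|
| eta | 0.20 M | 0.010 M | 2 mM | run made earlier |  |
| epsilon | 0.20 M | 0.010 M | 1 mM | run made earlier |  |
| delta | 0.20 M | 0.010 M | 1.5 mM | run made earlier |  |
| beta | 0.20 M | 0.015 M | 2 mM | run made earlier |  |
| teal | 0.20 M | 0.0100 M | 2.0 mM | everything together in a closed stirred flask, run for 3.0 min | 3.0 min |
| violet | 0.20 M | 0.0100 M | 2.0 mM | one stirred flow tank at steady state, fed with the mixture as stated, mean residence time 3.0 min |  |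
| amber | 0.20 M (fed, over 1.50 min) | 0.0100 M | 2.0 mM | all but free monomer at the start; free monomer goes in evenly over 1.50 min, the run ends at 3.0 min | 3.0 min |

- eta (time / min: monomer in chains / %, free monomer / %): 0.667: 10.8, 85.4; 1.33: 18.3, 76.4; 2.00: 26.2, 70.4; 2.50: 27.9, 67.5; 3.00: 29.0, 66.5
- epsilon (time / min: monomer in chains / %, free monomer / %): 0.667: 6.9, 90.2; 1.33: 10.1, 82.0; 2.00: 17.1, 78.4; 3.00: 22.6, 72.0; 4.00: 25.8, 69.4
- delta (time / min: monomer in chains / %, free monomer / %): 0.667: 8.6, 87.5; 1.33: 13.8, 80.3; 2.00: 22.1, 73.5; 3.00: 27.2, 69.4; 4.00: 30.6, 63.9
- beta (time / min: monomer in chains / %, free monomer / %): 0.250: 2.1, 94.4; 0.500: 6.6, 88.7; 1.00: 13.8, 79.4; 2.00: 22.0, 70.3; 4.00: 30.8, 62.4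

(scatter of a reading: 1 percentage point)

- monomer in chains is meant together with its idle complex
- the stated concentrations are those of everything mixed, before any reaction; amounts are the same in each set-up
- the earlier runs were read with a standard deviation of 1 percentage point
- candidate steps: free monomer + initiator -> living end + monomer in chains; free monomer + living end -> monomer in chains + living end; monomer in chains + living end -> free monomer + living end; initiator + monomer in chains <-> idle complex; protic impurity + free monomer -> quenched substrate; monomer in chains + initiator <-> isomer of the product + initiator
- the feed brings no volume worth counting
- the earlier runs were made in a closed, stirred flask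

- the set-up with the highest amount of monomer in chains at the outlet or at the end, in percent of the free monomer put in ("none" if the first two lie within 2 percentage points) (teal / violet / amber / none)
- amount of monomer in chains at the outlet or at the end, in percent of the free monomer put in, teal
- amount of monomer in chains at the outlet or at the end, in percent of the free monomer put in, violet
- amount of monomer in chains at the outlet or at the end, in percent of the free monomer put in, amber

Two of us read the eta run, which has teal's recipe. I hold that monomer in chains, P, climbs towards a plateau P∞ with a gap that shrinks in proportion to itself, a pseudo-first-order approach, so that over a time t the gap falls by the factor exp(−λt). The gain over a second equal interval is then that factor times the gain over the first. The readings at 0.667 min and 1.33 min therefore give λ = 0.547 /min, and this relaxation rate, the speed at which the gap closes at any moment divided by the gap at that moment, is what I carry. The same readings give P∞ = 35.3%, with their scatter.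

My colleague points to the last eta readings, 27.9% and 29.0%, a gain of 1.1 percentage points with readings scattered by 1 point. She says the eta flask already stands on its plateau, so the vessel hardly counts and the answer is none.

I answer that at 3.0 min the gap is still 19.4% of P∞, which gives 28.5% for teal. In violet, with mean residence time θ of the same length, outflow balances the approach, so P is P∞ times λθ over one plus λθ, or 22.0%. In amber each portion of monomer relaxes from its own entry, and averaging over the dosing gives 24.7%. So I expect teal to stand higher than amber and amber higher than violet, assuming each flask shares eta's plateau.

The forecast takes my side with its own reckoning, slightly apart from mine. It reads the levelling as “reversible propagation or inhibition by the idle complex” and gives 28.8% for teal, 22% for violet and 25% for amber, with teal best.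

The flask gives 30.1% in teal, 25.1% in amber and 23.0% in violet, so teal is best, ahead of amber by 5 points against a margin of 2 points, and the forecast stands.

free monomer + initiator → living end + monomer in chains (k = 0.290 /M/s); free monomer + living end → monomer in chains + living end, rate k2*[living end]*[free monomer] (k = 6.20 /M/s); monomer in chains + living end → free monomer + living end, rate k3*[living end] as long as [monomer in chains] is above zero (k = 0.750 /s); initiator + monomer in chains ⇌ idle complex, settled at all times (K = 1.20 /M); protic impurity + free monomer → quenched substrate (k = 0.220 /M/s); monomer in chains + initiator ⇌ isomer of the product + initiator, rate k6*[initiator]*[monomer in chains] forward; the back reaction follows from the equilibrium constant (K = 0.370, k = 0.770 /M/s) The half-life of protic impurity by quenching, concentrations held at their charge, is 0.26 min in teal, shorter than the inverse of λ, the relaxation time read from eta, while the teal run lasts 1.64 such relaxation times. My colleague's view gets its region at 30.0 min, which is 16.4 relaxation times, where teal stands at 34.4% and amber at 34.5%.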